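The cyclohexenone ring is cut across two bonds: carbonyl carbon to the methyl-bearing ring-fusion carbon, and enone α-carbon to β-carbon. Step 4 makes both in one pot: the anion of a γ-hydroxy nitrile is C-acylated by a cyclopentenylacetic ester (α–β bond), then iron-hydride hydrogen-atom transfer to the ring alkene gives a tertiary radical that closes onto the nitrile carbon, the later carbonyl. It exploits the 1,3-relation of the carbonyl carbon and the β-carbon across the α-carbon (a masked 1,3-dione) and the adjacent quaternary ring-fusion carbons of the cis-hydrindane: the existing one steers the new one. The precursors are an ester from a Johnson–Claisen rearrangement and 4-hydroxy-4-methylpentanenitrile; the aryl-prenyl chain is coupled late.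

Key step: step 4

Remark: the sense of induction in step 1 is assigned by the usual model of the CBS reduction (alkenyl carbon as the large group); the dione 10 is drawn as one enol tautomer.

Step 1
Reactants: 1 2,3-dimethylcyclopent-2-en-1-one
Product: 2 (R)-2,3-dimethylcyclopent-2-en-1-ol
Conditions: (S)-2-methyl-CBS-oxazaborolidine (10 mol %), BH3·SMe2, THF, −20 °C; MeOH quench
Reagents that add atoms: none
Why: Corey–Bakshi–Shibata reduction, in which the oxazaborolidine–borane complex delivers hydride in a 1,2-sense to one face of the enone carbonyl with the methyl-substituted alkenyl carbon as the large group, which should set the (R)-carbinol centre.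

Step 2
Reactants: 2 (R)-2,3-dimethylcyclopent-2-en-1-ol
Product: 4 ethyl 2-[(1R)-1,2-dimethylcyclopent-2-en-1-yl]acetate, via ketene acetal 3 (not isolated)
Conditions: MeC(OEt)3, EtCO2H (cat.), 140 °C, EtOH distilled off
Reagents that add atoms: triethyl orthoacetate, CCOC(C)(OCC)OCC
Why: Johnson–Claisen rearrangement, in which the mixed ketene acetal undergoes a suprafacial [3,3]-sigmatropic shift inside the five-membered ring, so the new carbon–carbon bond forms on the face that carried the oxygen and the carbinol configuration is transferred to the new quaternary centre.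

Step 3
Reactants: 5 acetonitrile; 6 2,2-dimethyloxirane
Product: 7 4-hydroxy-4-methylpentanenitrile
Conditions: LDA, THF, −78 °C; then 6, −78 °C → rt
Reagents that add atoms: none
Why: Nucleophilic epoxide opening, in which lithiated acetonitrile attacks the unsubstituted carbon of the oxirane in an SN2 reaction and gives the tertiary alcohol directly.

Step 4
Reactants: 4 ethyl 2-[(1R)-1,2-dimethylcyclopent-2-en-1-yl]acetate; 7 4-hydroxy-4-methylpentanenitrile
Product: 9 (3aR,7aR)-7-amino-6-(2-hydroxy-2-methylpropyl)-3a,7a-dimethyl-1,2,3,3a,4,7a-hexahydro-5H-inden-5-one, via β-keto nitrile 8 (not isolated)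
Conditions: 7 (2.5 equiv), LDA (5 equiv), THF, −78 °C; then 4, −78 → 0 °C; AcOH, solvent exchange to EtOH; Fe(acac)3 (30 mol %), PhSiH3, 60 °C
Reagents that add atoms: none
Why: The α-lithiated nitrile (dianion of 7) attacks the ester carbonyl of 4 in a Claisen-type C-acylation (closest known type: acylation of nitrile anions by esters), which joins the future enone α- and β-carbons and gives the β-keto nitrile as its enolate. After neutralisation an iron hydride formed from Fe(acac)3 and PhSiH3 transfers a hydrogen atom to the unsubstituted carbon of the ring alkene, and the tertiary cyclopentyl radical adds to the nitrile carbon; the iminyl radical is reduced and the imine tautomerises to the vinylogous amide (closest known type: hydrogen-atom-transfer-initiated radical cyclisation of alkenyl nitriles to cyclic ketone equivalents). The six-membered ring closes in the 6-exo-dig mode. The new quaternary ring-fusion stereocentre is controlled by the existing quaternary carbon, because the three-atom tether that carries the nitrile can reach the radical only from its own face, so the ring fusion is cis and the two methyl groups end up cis. The step needs Markovnikov hydrogen transfer at the only alkene present and ring closure faster than a second hydrogen transfer; the first follows from tertiary radical stability, the second is favoured by the electrophilic α-keto nitrile carbon and the quaternary centre in the tether (Thorpe–Ingold effect). The competing closures (four-membered onto the ketone, 5-endo onto the enol) are disfavoured, and C-acylation is inherent to the nitrile anion.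

Step 5
Reactants: 9 (3aR,7aR)-7-amino-6-(2-hydroxy-2-methylpropyl)-3a,7a-dimethyl-1,2,3,3a,4,7a-hexahydro-5H-inden-5-one
Product: 10 (3aR,7aR)-5-(2-hydroxy-2-methylpropyl)-3a,7a-dimethylhexahydroindane-4,6-dione (6-hydroxy-4-oxo enol)
Conditions: 2 M KOH, EtOH–H2O, 80 °C; then 1 M HCl to pH 4, 0 °C; used crude
Reagents that add atoms: water, O
Why: Hydrolysis of a vinylogous amide, in which hydroxide adds to the amino-bearing carbon and ammonia is expelled (conjugate addition–elimination) to leave the 1,3-dione as its enolate, which resists retro-Claisen cleavage and is protonated only at the end.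

Step 6
Reactants: 10 (3aR,7aR)-5-(2-hydroxy-2-methylpropyl)-3a,7a-dimethylhexahydroindane-4,6-dione
Product: 11 (3aR,7aR)-6-(2-hydroxy-2-methylpropyl)-3a,7a-dimethyl-7-oxo-2,3,3a,4,7,7a-hexahydro-1H-inden-5-yl trifluoromethanesulfonate
Conditions: PhNTf2, Et3N, DMAP (cat.), CH2Cl2, 0 °C → rt
Reagents that add atoms: N-phenyl-bis(trifluoromethanesulfonimide), O=S(=O)(N(c1ccccc1)S(=O)(=O)C(F)(F)F)C(F)(F)F
Why: O-Sulfonylation of a 1,3-dione enolate, which should occur at the oxygen on the carbon next to the ring methylene because the other oxygen is shielded by the adjacent quaternary ring-fusion carbon, while the neutral tertiary alcohol does not react with this mild triflyl donor.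

Step 7
Reactants: 12 4-methoxy-2-methylphenol; 13 1-bromo-3-methylbut-2-ene (prenyl bromide)
Product: 14 4-methoxy-2-methyl-6-(3-methylbut-2-en-1-yl)phenol
Conditions: NaH, toluene, 0 °C; then 13, rt
Reagents that add atoms: none
Why: C-Alkylation of a phenoxide, in which the sodium phenoxide as a tight ion pair in a non-polar solvent attacks the allylic bromide through its only free ortho carbon (the para position is blocked) in preference to oxygen.

Step 8
Reactants: 14 4-methoxy-2-methyl-6-(3-methylbut-2-en-1-yl)phenol
Product: 15 tert-butyl[4-methoxy-2-methyl-6-(3-methylbut-2-en-1-yl)phenoxy]dimethylsilane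
Conditions: TBSCl, imidazole, DMF, 40 °C
Reagents that add atoms: tert-butyldimethylsilyl chloride, CC(C)(C)[Si](C)(C)Cl
Why: Silyl ether formation, in which imidazole-activated silyl chloride caps the hindered phenol oxygen so that it survives the selenium oxidation, the bromination and the basic coupling.

Step 9
Reactants: 15 tert-butyl[4-methoxy-2-methyl-6-(3-methylbut-2-en-1-yl)phenoxy]dimethylsilane
Product: 16 (2E)-4-{2-[(tert-butyldimethylsilyl)oxy]-5-methoxy-3-methylphenyl}-2-methylbut-2-en-1-ol
Conditions: SeO2 (cat.), t-BuOOH, CH2Cl2, rt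
Reagents that add atoms: tert-butyl hydroperoxide, CC(C)(C)OO
Why: Allylic oxidation with selenium dioxide, whose ene reaction and [2,3]-sigmatropic shift oxidise the methyl group trans to the chain on the more substituted alkene carbon and so give the (E)-allylic alcohol.

Step 10
Reactants: 16 (2E)-4-{2-[(tert-butyldimethylsilyl)oxy]-5-methoxy-3-methylphenyl}-2-methylbut-2-en-1-ol
Product: 17 {2-[(2E)-4-bromo-3-methylbut-2-en-1-yl]-4-methoxy-6-methylphenoxy}(tert-butyl)dimethylsilane
Conditions: CBr4, PPh3, CH2Cl2, 0 °C
Reagents that add atoms: carbon tetrabromide, BrC(Br)(Br)Br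
Why: Appel reaction, in which bromide displaces the oxyphosphonium group at the primary allylic carbon in an SN2 reaction under neutral conditions, so the (E)-alkene is kept.

Step 11
Reactants: 11 (3aR,7aR)-6-(2-hydroxy-2-methylpropyl)-3a,7a-dimethyl-7-oxo-2,3,3a,4,7,7a-hexahydro-1H-inden-5-yl trifluoromethanesulfonate; 17 {2-[(2E)-4-bromo-3-methylbut-2-en-1-yl]-4-methoxy-6-methylphenoxy}(tert-butyl)dimethylsilane
Product: 19 (3aR,7aR)-6-[(2E)-4-{2-[(tert-butyldimethylsilyl)oxy]-5-methoxy-3-methylphenyl}-2-methylbut-2-en-1-yl]-5-(2-hydroxy-2-methylpropyl)-3a,7a-dimethyl-1,2,3,3a,7,7a-hexahydro-4H-inden-4-one, via alkenyl boronate 18 (not isolated)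
Conditions: PdCl2(dppf) (5 mol %), B2pin2, KOAc, 1,4-dioxane, 80 °C; then 17, K3PO4, H2O, 60 °C
Reagents that add atoms: none
Why: Miyaura borylation followed by Suzuki–Miyaura allylation in one pot, in which zerovalent palladium first turns the vinyl triflate into the pinacol boronate and then forms the π-allyl complex of the bromide, which couples with the alkenyl boronate at its unsubstituted terminus with retention of the (E)-alkene (syn π-allyl) to give the skipped diene.

Step 12
Reactants: 19 the silyl ether from step 11
Product: 20 (3aR,7aR)-5-(2-hydroxy-2-methylpropyl)-6-[(2E)-4-(2-hydroxy-5-methoxy-3-methylphenyl)-2-methylbut-2-en-1-yl]-3a,7a-dimethyl-1,2,3,3a,7,7a-hexahydro-4H-inden-4-one (target)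
Conditions: TBAF, THF, 0 °C
Reagents that add atoms: none
Why: Fluoride-mediated desilylation, in which the strong silicon–fluorine bond drives cleavage of the aryl silyl ether under conditions that leave the enone, the skipped diene and the tertiary alcohol untouched.

Compound list
1 | 2,3-dimethylcyclopent-2-en-1-one | CC1=C(C)C(=O)CC1 | starting material
2 | (R)-2,3-dimethylcyclopent-2-en-1-ol | O[C@@H]1CCC(C)=C1C | intermediate
3 | (1R)-2,3-dimethylcyclopent-2-en-1-yl 1-ethoxyethenyl ether (ketene acetal) | C=C(OCC)O[C@@H]1CCC(C)=C1C | intermediate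
4 | ethyl 2-[(1R)-1,2-dimethylcyclopent-2-en-1-yl]acetate | CCOC(=O)C[C@@]1(C)CCC=C1C | intermediate
5 | acetonitrile | CC#N | starting material
6 | 2,2-dimethyloxirane | CC1(C)CO1 | starting material
7 | 4-hydroxy-4-methylpentanenitrile | CC(C)(O)CCC#N | intermediate
8 | 4-[(1R)-1,2-dimethylcyclopent-2-en-1-yl]-2-(2-hydroxy-2-methylpropyl)-3-oxobutanenitrile (both epimers at the nitrile-bearing carbon) | CC(C)(O)CC(C#N)C(=O)C[C@@]1(C)CCC=C1C | intermediate
9 | (3aR,7aR)-7-amino-6-(2-hydroxy-2-methylpropyl)-3a,7a-dimethyl-1,2,3,3a,4,7a-hexahydro-5H-inden-5-one (cis-fused) | CC(C)(O)CC1=C(N)[C@]2(C)CCC[C@]2(C)CC1=O | intermediate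
10 | (3aR,7aR)-5-(2-hydroxy-2-methylpropyl)-3a,7a-dimethylhexahydroindane-4,6-dione, drawn as the 6-hydroxy-4-oxo enol | CC(C)(O)CC1=C(O)C[C@@]2(C)CCC[C@@]2(C)C1=O | intermediate
11 | (3aR,7aR)-6-(2-hydroxy-2-methylpropyl)-3a,7a-dimethyl-7-oxo-2,3,3a,4,7,7a-hexahydro-1H-inden-5-yl trifluoromethanesulfonate | CC(C)(O)CC1=C(OS(=O)(=O)C(F)(F)F)C[C@@]2(C)CCC[C@@]2(C)C1=O | intermediate
12 | 4-methoxy-2-methylphenol | COc1ccc(O)c(C)c1 | starting material
13 | 1-bromo-3-methylbut-2-ene | CC(C)=CCBr | starting material
14 | 4-methoxy-2-methyl-6-(3-methylbut-2-en-1-yl)phenol | COc1cc(C)c(O)c(CC=C(C)C)c1 | intermediate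
15 | tert-butyl[4-methoxy-2-methyl-6-(3-methylbut-2-en-1-yl)phenoxy]dimethylsilane | COc1cc(C)c(O[Si](C)(C)C(C)(C)C)c(CC=C(C)C)c1 | intermediate
16 | (2E)-4-{2-[(tert-butyldimethylsilyl)oxy]-5-methoxy-3-methylphenyl}-2-methylbut-2-en-1-ol | COc1cc(C)c(O[Si](C)(C)C(C)(C)C)c(C/C=C(\C)CO)c1 | intermediate
17 | {2-[(2E)-4-bromo-3-methylbut-2-en-1-yl]-4-methoxy-6-methylphenoxy}(tert-butyl)dimethylsilane | COc1cc(C)c(O[Si](C)(C)C(C)(C)C)c(C/C=C(\C)CBr)c1 | intermediate
18 | (3aR,7aR)-5-(2-hydroxy-2-methylpropyl)-3a,7a-dimethyl-6-(4,4,5,5-tetramethyl-1,3,2-dioxaborolan-2-yl)-1,2,3,3a,7,7a-hexahydro-4H-inden-4-one | CC(C)(O)CC1=C(B3OC(C)(C)C(C)(C)O3)C[C@@]2(C)CCC[C@@]2(C)C1=O | intermediate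
19 | (3aR,7aR)-6-[(2E)-4-{2-[(tert-butyldimethylsilyl)oxy]-5-methoxy-3-methylphenyl}-2-methylbut-2-en-1-yl]-5-(2-hydroxy-2-methylpropyl)-3a,7a-dimethyl-1,2,3,3a,7,7a-hexahydro-4H-inden-4-one | COc1cc(C)c(O[Si](C)(C)C(C)(C)C)c(C/C=C(\C)CC2=C(CC(C)(C)O)C(=O)[C@]3(C)CCC[C@]3(C)C2)c1 | intermediate
20 | (3aR,7aR)-5-(2-hydroxy-2-methylpropyl)-6-[(2E)-4-(2-hydroxy-5-methoxy-3-methylphenyl)-2-methylbut-2-en-1-yl]-3a,7a-dimethyl-1,2,3,3a,7,7a-hexahydro-4H-inden-4-one | COc1cc(C)c(O)c(C/C=C(\C)CC2=C(CC(C)(C)O)C(=O)[C@]3(C)CCC[C@]3(C)C2)c1 | target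

Total step count: 12. Longest linear sequence: 7 steps (steps 1, 2, 4, 5, 6, 11, 12).

Steps most likely to fail

Step 4. The tertiary radical may take a second hydrogen atom from the iron hydride before the comparatively slow 6-exo-dig closure onto the nitrile, or the salts carried over from the acylation may slow the hydrogen-atom transfer. The fallback sets out from 8, isolated after the acylation stage, and generates the radical by halogen abstraction instead. The ring alkene is converted by a hydrogen-atom-transfer hydrochlorination (Co(salen), TsCl, PhSiH3) into the tertiary chloride 4-[(1R)-2-chloro-1,2-dimethylcyclopentyl]-2-(2-hydroxy-2-methylpropyl)-3-oxobutanenitrile F1. This is cyclised with (Me3Si)3SiH and AIBN under slow addition at high dilution, where no metal hydride competes with ring closure. Tautomerisation of the cyclic imine brings the sequence back to 9.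

Step 6. Sulfonylation may fall partly on the oxygen next to the quaternary carbon, or the free dione may close with its tertiary alcohol to a cyclic enol ether before it is trapped. The fallback sets out from 8 and fixes the leaving group before the ring is closed. The enolate of 8 is trapped with PhNTf2 and Et3N as (2E)-3-cyano-1-[(1R)-1,2-dimethylcyclopent-2-en-1-yl]-5-hydroxy-5-methylhex-2-en-2-yl trifluoromethanesulfonate F2; the isomer with the small linear nitrile cis to the cyclopentenylmethyl group should prevail. The iron-hydride radical cyclisation of F2 onto the nitrile then gives the conjugated N–H ketimine (3aR,7aR)-6-(2-hydroxy-2-methylpropyl)-7-imino-3a,7a-dimethyl-2,3,3a,4,7,7a-hexahydro-1H-inden-5-yl trifluoromethanesulfonate F3. Its hydrolysis on aqueous acidic work-up returns 11, with the triflate necessarily on the former ester carbon.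

Step 11. The hindered β-boryl enone 18 may lose boron by protodeboronation, or the π-allyl palladium complex may lose a β-hydrogen to a diene before transmetalation. The fallback sets out from 17 and inverts the polarity of the partners. Zinc dust and LiCl in THF should give the allylzinc reagent {(2E)-4-{2-[(tert-butyldimethylsilyl)oxy]-5-methoxy-3-methylphenyl}-2-methylbut-2-en-1-yl}zinc bromide F4. F4 is coupled with triflate 11 in a Negishi reaction (Pd(OAc)2, CPhos), a coupling known to favour the linear allyl isomer, and this comes back to the route at 19.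

Further compounds
F1 | step 4 | 4-[(1R)-2-chloro-1,2-dimethylcyclopentyl]-2-(2-hydroxy-2-methylpropyl)-3-oxobutanenitrile | CC(C)(O)CC(C#N)C(=O)C[C@@]1(C)CCCC1(C)Cl
F2 | step 6 | (2E)-3-cyano-1-[(1R)-1,2-dimethylcyclopent-2-en-1-yl]-5-hydroxy-5-methylhex-2-en-2-yl trifluoromethanesulfonate | CC(C)(O)C/C(C#N)=C(\OS(=O)(=O)C(F)(F)F)C[C@@]1(C)CCC=C1C
F3 | step 6 | (3aR,7aR)-6-(2-hydroxy-2-methylpropyl)-7-imino-3a,7a-dimethyl-2,3,3a,4,7,7a-hexahydro-1H-inden-5-yl trifluoromethanesulfonate | CC(C)(O)CC1=C(OS(=O)(=O)C(F)(F)F)C[C@@]2(C)CCC[C@@]2(C)C1=N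
F4 | step 11 | {(2E)-4-{2-[(tert-butyldimethylsilyl)oxy]-5-methoxy-3-methylphenyl}-2-methylbut-2-en-1-yl}zinc bromide | COc1cc(C)c(O[Si](C)(C)C(C)(C)C)c(C/C=C(\C)C[Zn]Br)c1
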